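The runs stem from a simulated flask from invented constants; noise was put on by code.

Starting material charged does not vanish, so in this flask I assume that it stands either free or as first product, with the two peaks adding up to the charge, and that one reading gives the other.

| flask | starting material | coupling partner | temperature | remark | time |
|---|---|---|---|---|---|
| south | 0.020 M | 0.95 equiv | 20 °C | the very flask that is asked about, followed so far |  |
| north-east | 0.020 M | 0.95 equiv | 15 °C | run made earlier |  |
| flask | 0.020 M | 0.950 equiv | 20 °C |  | 2.5 h |

- south (time / min: first product / %): 12.0: 34; 20.0: 35; 30.0: 39; 40.0: 44; 60.0: 43; 90.0: 47; 150: 46
- north-east (time / min: first product / %): 12.0: 24; 20.0: 28; 30.0: 36; 40.0: 39; 60.0: 43; 90.0: 41; 150: 48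

(standard deviation of a reading: 2 percentage points)

- first product, in percent of the starting material first charged, at 2.5 h
- the remedy with the largest gain of first product, or "none" below 2 percentage points (red / green / teal / violet / none)
- first product present, with what was taken out counted in, in percent of the starting material first charged, after teal
- first product present, with what was taken out counted in, in percent of the starting material first charged, after violet

- red: at 2.5 h add coupling partner, 100% of the amount charged, then wait 2.5 h
- green: at 2.5 h take out 90% of the first product then present, then wait 2.5 h
- teal: change nothing and wait 2.5 h more
- violet: at 2.5 h raise the temperature by 15 K, then wait 2.5 h

- first product that was removed still counts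
- additions bring no volume worth counting

**What do the runs show?** The south run is flat: 47% at 90.0 min, 46% at 150 min. The north-east run, at 15 °C, reads 24% against 34% at 12.0 min, but ends at 48%. The last readings of the two runs average 47.0%, which on my assumption leaves 53.0% of the starting material.

**What is your quantity?** I reckon 0.933: first product over starting material left at the stop, per equivalent of partner charged. I call it the stop ratio.

**Why should that hold steady?** Suppose partner is lost by meeting partner, two at a time, with the same rate constant as for its meeting with starting material, and that it is lost in no other way. Then the ratio is 1, whatever the charge, and the reading lies near that.

**And the weak spot?** If partner is lost on first product instead, more partner eats the product. Both runs carry 0.95 equiv of partner, so they do not test a change of charge, and this is my bet.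

**Your answers?** Now about 47.0%, and the same after teal and violet. For red, the rest acts as a fresh flask: new rest equals rest over one plus ratio times added partner over rest. That gains 33 percentage points, so I say red.

The forecast gives 46.5% now, 47% after teal, 47% after violet, and none as best remedy. It grants that “Adding partner restarts the chain”, but expects first product to fall, so it parts from my call on red.

The flask gives 48.1% now, 48.2% after teal, 48.2% after violet, and red as best. Red gains 31 points, more than green's 0.088 points, teal's 0.085 points or violet's 0.086 points.

    starting material + coupling partner → first product (k = 3.30 /M/min, Ea = 58.0 kJ/mol)
    coupling partner + first product → double product (k = 0.0580 /M/min, Ea = 62.0 kJ/mol)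
    2 coupling partner → self-condensation product (k = 3.30 /M/min, Ea = 43.0 kJ/mol)
    (constants at 20 °C)

This flask has come to rest. At 150 min the coupling partner, its limiting reagent, stands at 0.094% of its charge, and 0% at 1500 min. Ten times the time leaves first product at 48.2%, while starting material reads 51.5% against 52%. The stop ratio from the flask's own figures, first product over the starting material still free, is 0.982.

A neighbour charged with 2.40 equiv of partner: ratio times charge, over one plus that, gives 69.1% first product. The neighbour gives 68.8%.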